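Ring B is grown on the ether oxygen of ring A instead of being coupled to it. Its meta-related oxygens (aryloxy at B2, methoxy at B4, hydrogen at B3 between them) are read as an ynol ether carbon and a ketene carbonyl carbon. Irradiating a diazo ketoester with the ethynyl ether of dibenzylated ring A sets off Wolff shift, [2+2] addition, four-electron opening and six-electron closure. One operation therefore delivers the tetrasubstituted ring B, its ester at B1, the masked pentanoyl group at B6 and the diaryl ether, as the B4 phenol. The precursor is a methyl 2-diazo-3-oxopent-4-enoate whose C-4 carries the ketone as a butyl-substituted dioxolane.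

Key step: step 12

Remark: ring B locants are B1 (carries CO2Me), B2 (ether oxygen), B3 (H), B4 (OMe), B5 (H), B6 (pentanoyl). The target is achiral, and the racemic Mannich base, diazo carbinol and cyclobutenone lose their stereocentres again. Methyl diazoacetate is made in the route and handled only in solution.

Step 1
Reactants: 1 olivetol (5-pentylbenzene-1,3-diol)
Product: 3 2,4-dihydroxy-6-pentylbenzaldehyde, via iminium chloride 2 (not isolated)
Conditions: POCl3 (1.2 equiv), DMF, 0 °C to rt; then ice-water
Reagents that add atoms: N,N-dimethylformamide, CN(C)C=O; water, O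
Why: Vilsmeier–Haack formylation: the chloroiminium ion attacks the resorcinol carbon para to one hydroxyl and ortho to the other (next to the pentyl chain) rather than the carbon squeezed between both hydroxyls, and water hydrolyses iminium salt 2.

Step 2
Reactants: 3 2,4-dihydroxy-6-pentylbenzaldehyde
Product: 4 2,4-bis(benzyloxy)-6-pentylbenzaldehyde
Conditions: BnBr (2.5 equiv), K2CO3 (3 equiv), DMF, 60 °C
Reagents that add atoms: benzyl bromide, BrCc1ccccc1
Why: Williamson ether synthesis; warm DMF and excess carbonate should also alkylate the hydroxyl that is hydrogen-bonded to the aldehyde.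

Step 3
Reactants: 4 2,4-bis(benzyloxy)-6-pentylbenzaldehyde
Product: 6 2,4-bis(benzyloxy)-6-pentylphenol, via aryl formate 5 (not isolated)
Conditions: mCPBA (1.3 equiv), CH2Cl2, 0 °C to rt; aq NaHCO3 wash; crude 5, K2CO3 (0.2 equiv), MeOH, rt, argon
Reagents that add atoms: 3-chloroperbenzoic acid, OOC(=O)c1cccc(Cl)c1
Why: Baeyer–Villiger (Dakin-type) oxidation: the electron-rich aryl group migrates in the Criegee adduct to give formate 5, which base-catalysed methanolysis converts into the phenol.

Step 4
Reactants: 6 2,4-bis(benzyloxy)-6-pentylphenol; 7 trichloroethylene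
Product: 9 1,5-bis(benzyloxy)-2-{[(E)-1,2-dichloroethenyl]oxy}-3-pentylbenzene, via dichloroacetylene 8 (not isolated)
Conditions: 7 (1.5 equiv), K2CO3 (2.5 equiv), DMF, 70 °C, argon
Reagents that add atoms: none
Why: Elimination–addition vinylation of a phenol: carbonate dehydrochlorinates 7 to the slim, linear dichloroacetylene, which accepts even the doubly ortho-substituted phenoxide, and anti addition of ArO–H sets the E geometry.

Step 5
Reactants: 9 1,5-bis(benzyloxy)-2-{[(E)-1,2-dichloroethenyl]oxy}-3-pentylbenzene
Product: 12 1,5-bis(benzyloxy)-2-(ethynyloxy)-3-pentylbenzene, via chloroalkyne 10 (not isolated), via lithium acetylide 11 (not isolated)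
Conditions: n-BuLi (2.3 equiv), Et2O, −78 to −40 °C; H2O, −78 °C; cold work-up, short plug of basic alumina, used at once
Reagents that add atoms: none
Why: Dichlorovinyl ether route to ynol ethers: vinylic deprotonation and loss of LiCl give chloroalkyne 10, lithium–chlorine exchange gives acetylide 11, cold protonation gives the terminal alkyne, and the benzyl ethers are inert to n-BuLi at these temperatures.

Step 6
Reactants: 13 methyl 3-oxoheptanoate
Product: 14 methyl 2-(2-butyl-1,3-dioxolan-2-yl)acetate
Conditions: HOCH2CH2OH (3 equiv), p-TsOH·H2O (cat.), toluene, reflux, Dean–Stark trap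
Reagents that add atoms: ethylene glycol, OCCO
Why: Acid-catalysed ketalisation driven by azeotropic removal of water; only the ketone carbonyl of the β-keto ester is electrophilic enough to react.

Step 7
Reactants: 14 methyl 2-(2-butyl-1,3-dioxolan-2-yl)acetate
Product: 15 2-(2-butyl-1,3-dioxolan-2-yl)acetaldehyde
Conditions: i-Bu2AlH (1.1 equiv), CH2Cl2, −78 °C; MeOH; aq potassium sodium tartrate
Reagents that add atoms: none
Why: Partial ester reduction with i-Bu2AlH: the tetrahedral aluminium hemiacetal, held by chelation to a dioxolane oxygen, survives at −78 °C and releases the aldehyde only on work-up.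

Step 8
Reactants: 15 2-(2-butyl-1,3-dioxolan-2-yl)acetaldehyde
Product: 17 2-(2-butyl-1,3-dioxolan-2-yl)prop-2-enal, via Mannich base 16 (not isolated)
Conditions: [Me2N=CH2]I (Eschenmoser's salt, 2.5 equiv), Et3N (4 equiv), CH2Cl2, rt
Reagents that add atoms: dimethyl(methylidene)ammonium iodide, C=[N+](C)C.[I-]
Why: Mannich α-methylenation of an aldehyde: the enol of 15 adds to the iminium ion, racemic Mannich base 16 loses dimethylamine by β-elimination (its stereocentre vanishes), the amine should leave faster than a ketal oxygen, and the product has no α-hydrogen left.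

Step 9
Reactants: 18 glycine methyl ester hydrochloride
Product: 19 methyl diazoacetate
Conditions: NaNO2 (1.2 equiv), H2SO4 (cat.), H2O/CH2Cl2, −5 °C; dried, solvent exchanged for THF below 20 °C, never distilled
Reagents that add atoms: sodium nitrite, [Na+].[O-]N=O
Why: Diazotisation of an α-amino ester: the diazonium ion loses its acidic α-proton to give the ester-stabilised diazo compound, which is extracted into the organic layer as it forms.

Step 10
Reactants: 17 2-(2-butyl-1,3-dioxolan-2-yl)prop-2-enal; 19 methyl diazoacetate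
Product: 21 methyl 4-(2-butyl-1,3-dioxolan-2-yl)-2-diazo-3-hydroxypent-4-enoate (racemic), via lithiated diazoacetate 20 (not isolated)
Conditions: LiN(i-Pr)2 (1.1 equiv) added to 17 + 19 (1.1 equiv), THF, −78 °C; AcOH, −78 °C
Reagents that add atoms: none
Why: Aldol-type addition of a lithiated diazoacetate to an aldehyde: at −78 °C 1,2-addition to the non-enolisable enal should outrun dipolar cycloaddition to the alkene, and the carbinol centre forms without control (racemic) because step 11 removes it.

Step 11
Reactants: 21 methyl 4-(2-butyl-1,3-dioxolan-2-yl)-2-diazo-3-hydroxypent-4-enoate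
Product: 22 methyl 4-(2-butyl-1,3-dioxolan-2-yl)-2-diazo-3-oxopent-4-enoate
Conditions: IBX (2-iodoxybenzoic acid, 1.5 equiv), DMSO, rt
Reagents that add atoms: none
Why: IBX oxidation of a β-hydroxy-α-diazo ester: the neutral conditions leave the diazo group, ketal and 1,1-disubstituted alkene alone, and the doubly acceptor-substituted diazo group is too poor a dipole to attack the new enone.

Step 12
Reactants: 12 1,5-bis(benzyloxy)-2-(ethynyloxy)-3-pentylbenzene; 22 methyl 4-(2-butyl-1,3-dioxolan-2-yl)-2-diazo-3-oxopent-4-enoate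
Product: 27 methyl 2-[2,4-bis(benzyloxy)-6-pentylphenoxy]-6-(2-butyl-1,3-dioxolan-2-yl)-4-hydroxybenzoate, via vinylketene 23 (not isolated), via cyclobutenone 24 (not isolated), via dienylketene 25 (not isolated), via cyclohexadienone 26 (not isolated)
Conditions: 22 (1.0 equiv), 12 (1.2 equiv), degassed ClCH2CH2Cl (0.1 M), hν (300 nm lamps, Pyrex), rt, until N2 evolution stops; then 80 °C
Reagents that add atoms: none
Why: Excitation of 22 releases N2 while the C-4 alkenyl carbon (B6) moves from the ketone carbon (future B4) onto the former diazo carbon (B1); this photochemical Wolff rearrangement makes bond B1–B6 and produces vinylketene 23, in which B1 holds the ester. Ynol ether 12 is most electron-rich at its CH terminus, which attacks the electrophilic central carbon of the ketene, and C–C collapse of the zwitterion completes a [2+2] cycloaddition that closes the transient four-membered ring of 24 and forms B3–B4 and B1–B2. Cyclobutenone 24 then opens (light or 80 °C) in a conrotatory four-electron process that breaks B1–B4, the Z isomer of dienylketene 25 closes ring B by a disrotatory six-electron electrocyclisation (B4–B5), and dienone 26 tautomerises to phenol 27; because the opening is reversible, material that opens the unproductive way is fed back. The closest known reaction type is the Danheiser benzannulation in its diazo ketone form with alkoxyacetylenes. No stereocentre is kept (the quaternary carbon of racemic 24 becomes sp2), so only regio- and chemoselectivity are needed: the donor–acceptor pairing fixes the orientation (alkyne CH becomes B3, the oxygen-bearing alkyne carbon becomes B2 beside B1), and the ketal removes the second ketone, leaving only the weakly nucleophilic ester carbonyl as a possible heterodiene terminus for a competing [4+2] addition. Both ring A hydroxyls are benzylated so that no OH traps the ketene, the aryl ynol ether has no β-hydrogen and cannot fragment by a retro-ene path on heating, and Pyrex-filtered 300 nm light addresses the diazo chromophore rather than the aryl ethers.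

Step 13
Reactants: 27 methyl 2-[2,4-bis(benzyloxy)-6-pentylphenoxy]-6-(2-butyl-1,3-dioxolan-2-yl)-4-hydroxybenzoate
Product: 28 methyl 2-[2,4-bis(benzyloxy)-6-pentylphenoxy]-6-(2-butyl-1,3-dioxolan-2-yl)-4-methoxybenzoate
Conditions: MeI (2 equiv), K2CO3 (2 equiv), acetone, 40 °C
Reagents that add atoms: iodomethane, CI
Why: Williamson O-methylation of the only free hydroxyl (B4); the doubly ortho-flanked ester, the ketal and the benzyl ethers are inert to carbonate.

Step 14
Reactants: 28 methyl 2-[2,4-bis(benzyloxy)-6-pentylphenoxy]-6-(2-butyl-1,3-dioxolan-2-yl)-4-methoxybenzoate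
Product: 29 methyl 2-[2,4-bis(benzyloxy)-6-pentylphenoxy]-4-methoxy-6-pentanoylbenzoate
Conditions: 1 M aq HCl/THF (1:4), rt to 40 °C
Reagents that add atoms: water, O
Why: Acid-catalysed ketal hydrolysis through the benzylic oxocarbenium ion; the absence of methanol prevents ester or pseudo-ester exchange, and dilute acid leaves benzyl ethers, methyl ester and diaryl ether untouched.

Step 15
Reactants: 29 methyl 2-[2,4-bis(benzyloxy)-6-pentylphenoxy]-4-methoxy-6-pentanoylbenzoate
Product: 30 methyl 2-(2,4-dihydroxy-6-pentylphenoxy)-4-methoxy-6-pentanoylbenzoate (CNP0313056.0)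
Conditions: H2 (1 atm), Pd/C (10 wt % Pd), EtOAc, rt, stopped after uptake of two equivalents of H2
Reagents that add atoms: none
Why: Catalytic hydrogenolysis of aryl benzyl ethers: in neutral EtOAc at 1 atm O-benzyl cleavage should be much faster than reduction of the aryl ketone, which the neighbouring ester twists out of conjugation.

Compound list
1 | olivetol (5-pentylbenzene-1,3-diol) | CCCCCc1cc(O)cc(O)c1 | starting material
2 | (2,4-dihydroxy-6-pentylbenzylidene)dimethylammonium chloride | CCCCCc1cc(O)cc(O)c1C=[N+](C)C.[Cl-] | intermediate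
3 | 2,4-dihydroxy-6-pentylbenzaldehyde | CCCCCc1cc(O)cc(O)c1C=O | intermediate
4 | 2,4-bis(benzyloxy)-6-pentylbenzaldehyde | CCCCCc1cc(OCc2ccccc2)cc(OCc2ccccc2)c1C=O | intermediate
5 | 2,4-bis(benzyloxy)-6-pentylphenyl formate | CCCCCc1cc(OCc2ccccc2)cc(OCc2ccccc2)c1OC=O | intermediate
6 | 2,4-bis(benzyloxy)-6-pentylphenol | CCCCCc1cc(OCc2ccccc2)cc(OCc2ccccc2)c1O | intermediate
7 | trichloroethylene | ClC=C(Cl)Cl | starting material
8 | dichloroacetylene | ClC#CCl | intermediate
9 | 1,5-bis(benzyloxy)-2-{[(E)-1,2-dichloroethenyl]oxy}-3-pentylbenzene | Cl/C=C(/Cl)Oc1c(CCCCC)cc(OCc2ccccc2)cc1OCc1ccccc1 | intermediate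
10 | 1,5-bis(benzyloxy)-2-[(chloroethynyl)oxy]-3-pentylbenzene | ClC#COc1c(CCCCC)cc(OCc2ccccc2)cc1OCc1ccccc1 | intermediate
11 | lithium [2,4-bis(benzyloxy)-6-pentylphenoxy]acetylide | [Li]C#COc1c(CCCCC)cc(OCc2ccccc2)cc1OCc1ccccc1 | intermediate
12 | 1,5-bis(benzyloxy)-2-(ethynyloxy)-3-pentylbenzene | C#COc1c(CCCCC)cc(OCc2ccccc2)cc1OCc1ccccc1 | intermediate
13 | methyl 3-oxoheptanoate | CCCCC(=O)CC(=O)OC | starting material
14 | methyl 2-(2-butyl-1,3-dioxolan-2-yl)acetate | CCCCC1(CC(=O)OC)OCCO1 | intermediate
15 | 2-(2-butyl-1,3-dioxolan-2-yl)acetaldehyde | CCCCC1(CC=O)OCCO1 | intermediate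
16 | 2-(2-butyl-1,3-dioxolan-2-yl)-3-(dimethylamino)propanal (racemic) | CCCCC1(C(CN(C)C)C=O)OCCO1 | intermediate
17 | 2-(2-butyl-1,3-dioxolan-2-yl)prop-2-enal | CCCCC1(C(=C)C=O)OCCO1 | intermediate
18 | glycine methyl ester hydrochloride | COC(=O)CN.Cl | starting material
19 | methyl diazoacetate | COC(=O)C=[N+]=[N-] | intermediate
20 | methyl diazo(lithio)acetate | COC(=O)C([Li])=[N+]=[N-] | intermediate
21 | methyl 4-(2-butyl-1,3-dioxolan-2-yl)-2-diazo-3-hydroxypent-4-enoate (racemic) | C=C(C1(CCCC)OCCO1)C(O)C(=[N+]=[N-])C(=O)OC | intermediate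
22 | methyl 4-(2-butyl-1,3-dioxolan-2-yl)-2-diazo-3-oxopent-4-enoate | C=C(C1(CCCC)OCCO1)C(=O)C(=[N+]=[N-])C(=O)OC | intermediate
23 | methyl 3-(2-butyl-1,3-dioxolan-2-yl)-2-(oxomethylidene)but-3-enoate | C=C(C1(CCCC)OCCO1)C(=C=O)C(=O)OC | intermediate
24 | methyl 2-[2,4-bis(benzyloxy)-6-pentylphenoxy]-1-[1-(2-butyl-1,3-dioxolan-2-yl)ethenyl]-4-oxocyclobut-2-ene-1-carboxylate (racemic) | COC(=O)C1(C(=C)C2(CCCC)OCCO2)C(=O)C=C1Oc1c(CCCCC)cc(OCc2ccccc2)cc1OCc1ccccc1 | intermediate
25 | methyl (2Z)-3-[2,4-bis(benzyloxy)-6-pentylphenoxy]-2-[1-(2-butyl-1,3-dioxolan-2-yl)ethenyl]-5-oxopenta-2,4-dienoate | C=C(C1(CCCC)OCCO1)/C(C(=O)OC)=C(\C=C=O)Oc1c(CCCCC)cc(OCc2ccccc2)cc1OCc1ccccc1 | intermediate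
26 | methyl 6-[2,4-bis(benzyloxy)-6-pentylphenoxy]-2-(2-butyl-1,3-dioxolan-2-yl)-4-oxocyclohexa-1,5-diene-1-carboxylate | COC(=O)C1=C(C2(CCCC)OCCO2)CC(=O)C=C1Oc1c(CCCCC)cc(OCc2ccccc2)cc1OCc1ccccc1 | intermediate
27 | methyl 2-[2,4-bis(benzyloxy)-6-pentylphenoxy]-6-(2-butyl-1,3-dioxolan-2-yl)-4-hydroxybenzoate | CCCCCc1cc(OCc2ccccc2)cc(OCc2ccccc2)c1Oc1cc(O)cc(C2(CCCC)OCCO2)c1C(=O)OC | intermediate
28 | methyl 2-[2,4-bis(benzyloxy)-6-pentylphenoxy]-6-(2-butyl-1,3-dioxolan-2-yl)-4-methoxybenzoate | CCCCCc1cc(OCc2ccccc2)cc(OCc2ccccc2)c1Oc1cc(OC)cc(C2(CCCC)OCCO2)c1C(=O)OC | intermediate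
29 | methyl 2-[2,4-bis(benzyloxy)-6-pentylphenoxy]-4-methoxy-6-pentanoylbenzoate | CCCCCc1cc(OCc2ccccc2)cc(OCc2ccccc2)c1Oc1cc(OC)cc(C(=O)CCCC)c1C(=O)OC | intermediate
30 | methyl 2-(2,4-dihydroxy-6-pentylphenoxy)-4-methoxy-6-pentanoylbenzoate | CCCCCc1cc(O)cc(O)c1Oc1cc(OC)cc(C(=O)CCCC)c1C(=O)OC | target

Total step count: 15.
Longest linear sequence: 9 steps (steps 1–5, then 12–15). The branch through steps 6, 7, 8, 10 and 11, then 12–15, is equally long.

Steps most likely to fail

Step 12.
- **What may go wrong:** The zwitterion from ketene and ynol ether may close through the ester oxygen (hetero-[4+2] addition) instead of through carbon. The crowded B1–B2 bond may also form so slowly that the ketene dimerises or acylates the phenol already formed. The free carbene may be captured by a dioxolane oxygen, or the ynol ether may polymerise under light.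
- **Fallback (ring B made separately, ether bond made by cross-coupling):** it sets out from phenol 6 and comes back at ketone 29.
  - 3,5-Dimethoxybenzonitrile and n-BuMgBr give, after acidic hydrolysis of the imine, 1-(3,5-dimethoxyphenyl)pentan-1-one F1.
  - NBS in MeCN brominates the position para to one methoxy group and next to the acyl group to give 1-(2-bromo-3,5-dimethoxyphenyl)pentan-1-one F2.
  - Methoxycarbonylation (Pd(OAc)2, 1,1'-bis(diphenylphosphino)ferrocene, CO, Et3N, MeOH/DMF, 90 °C) gives methyl 2,4-dimethoxy-6-pentanoylbenzoate F3.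
  - BCl3 (CH2Cl2, −78 to 0 °C) cleaves only the methyl ether chelated to the ester carbonyl and gives methyl 2-hydroxy-4-methoxy-6-pentanoylbenzoate F4.
  - Tf2O and pyridine give methyl 4-methoxy-6-pentanoyl-2-{[(trifluoromethyl)sulfonyl]oxy}benzoate F5.
  - Buchwald–Hartwig C–O coupling of this triflate with 6 (Pd(OAc)2, t-BuXPhos, K3PO4, toluene, 100 °C) gives 29, and step 15 completes the synthesis.

Step 8.
- **What may go wrong:** Under amine base the enol form of the β-ketal aldehyde or of its Mannich base may expel a dioxolane oxygen (E1cB ring opening) in competition with the Mannich addition and amine loss. The enal may also oligomerise.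
- **Fallback (methylene carbon installed before the ketal exists and unveiled without base):** it sets out from keto ester 13 and comes back at enal 17.
  - 13 is alkylated at its doubly activated carbon with chloromethyl phenyl sulfide (NaH, NaI, DMF) to give methyl 3-oxo-2-[(phenylsulfanyl)methyl]heptanoate F6.
  - Ketalisation as in step 6 gives methyl 2-(2-butyl-1,3-dioxolan-2-yl)-3-(phenylsulfanyl)propanoate F7.
  - i-Bu2AlH at −78 °C gives 2-(2-butyl-1,3-dioxolan-2-yl)-3-(phenylsulfanyl)propanal F8.
  - NaIO4 in aqueous MeOH gives 3-(benzenesulfinyl)-2-(2-butyl-1,3-dioxolan-2-yl)propanal F9 (mixture of diastereomers; F6–F8 are racemic).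
  - Thermal sulfoxide syn elimination of F9 (toluene, 80–110 °C, CaCO3) gives 17.

Step 5.
- **What may go wrong:** The terminal aryl ethynyl ether may oligomerise or take up water during aqueous work-up, concentration and chromatography, so that too little intact alkyne reaches step 12.
- **Fallback (silyl-masked alkyne):** it sets out from dichlorovinyl ether 9 and comes back at 12.
  - Acetylide 11, made as in step 5, is quenched with Me3SiCl in place of water to give {[2,4-bis(benzyloxy)-6-pentylphenoxy]ethynyl}(trimethyl)silane F10, which should tolerate chromatography and storage.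
  - K2CO3 in MeOH at 0 °C removes silicon just before the photolysis.
  - The pentane extract of 12 is exchanged into ClCH2CH2Cl without being taken to dryness.

Further compounds
F1 | step 12 | 1-(3,5-dimethoxyphenyl)pentan-1-one | CCCCC(=O)c1cc(OC)cc(OC)c1
F2 | step 12 | 1-(2-bromo-3,5-dimethoxyphenyl)pentan-1-one | CCCCC(=O)c1cc(OC)cc(OC)c1Br
F3 | step 12 | methyl 2,4-dimethoxy-6-pentanoylbenzoate | CCCCC(=O)c1cc(OC)cc(OC)c1C(=O)OC
F4 | step 12 | methyl 2-hydroxy-4-methoxy-6-pentanoylbenzoate | CCCCC(=O)c1cc(OC)cc(O)c1C(=O)OC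
F5 | step 12 | methyl 4-methoxy-6-pentanoyl-2-{[(trifluoromethyl)sulfonyl]oxy}benzoate | CCCCC(=O)c1cc(OC)cc(OS(=O)(=O)C(F)(F)F)c1C(=O)OC
F6 | step 8 | methyl 3-oxo-2-[(phenylsulfanyl)methyl]heptanoate | CCCCC(=O)C(CSc1ccccc1)C(=O)OC
F7 | step 8 | methyl 2-(2-butyl-1,3-dioxolan-2-yl)-3-(phenylsulfanyl)propanoate | CCCCC1(C(CSc2ccccc2)C(=O)OC)OCCO1
F8 | step 8 | 2-(2-butyl-1,3-dioxolan-2-yl)-3-(phenylsulfanyl)propanal | CCCCC1(C(CSc2ccccc2)C=O)OCCO1
F9 | step 8 | 3-(benzenesulfinyl)-2-(2-butyl-1,3-dioxolan-2-yl)propanal | CCCCC1(C(CS(=O)c2ccccc2)C=O)OCCO1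
F10 | step 5 | {[2,4-bis(benzyloxy)-6-pentylphenoxy]ethynyl}(trimethyl)silane | C[Si](C)(C)C#COc1c(CCCCC)cc(OCc2ccccc2)cc1OCc1ccccc1
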